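**Retrosynthetic overview**

1. The tiglate is put on last. Before it, the ten-membered carbocycle is closed as the last ring by forming C7–C8: the vinylic C7–Br of a β-bromobutenolide adds to a C8 aldehyde under Ni/Cr mediation (Nozaki–Hiyama–Kishi), which also creates the C8 carbinol.
2. Enabling feature: C8 is a carbinol carbon bonded to C7, the β-carbon of the butenolide ring (O–C12(=O)–C11=C7–C6). C7 is sp2 and can carry a halogen, so the ring bond C7–C8 is a vinyl-metal/aldehyde bond.
3. The bromobutenolide comes from a cis-epoxy aldehyde (C6) and ethyl 2-(acetoxymethyl)-3,3-dibromoacrylate. C7 is a geminal linchpin: one C–Br (Br/Mg exchange) makes C6–C7 and the lactone, the other is kept for the ring closure.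
4. The chain comes from nerol: Sharpless epoxidation (C4, C5), ozonolysis to the C1 aldehyde, Brown (E)-crotylboration (C1, C10). The crotyl vinyl group is the masked C8 aldehyde.
5. Order of ring formation: oxirane (step 1), butenolide (step 10), ten-membered carbocycle (step 13).

Key step: step 13

Remark: germacrane numbering of the target is used for every compound (C1 CH–OAc, C4–C5 oxirane, C6 lactone CH–O, C7=C11 butenolide alkene, C8 tiglate carbinol, C10 CH–CH3, C12 lactone C=O, C13 CH2OAc); the target is read as (1S,4R,5S,6S,8S,10R) with an (E)-2-methylbut-2-enoate (tiglate).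

**Route**

Step 1
Reactants: 1 nerol
Product: 2 (2S,3R)-2,3-epoxynerol (4R,5S)
Conditions: Ti(Oi-Pr)4 (cat.), L-(+)-diethyl tartrate (cat.), t-BuOOH, 4 Å MS, CH2Cl2, −20 °C
Reagents that add atoms: tert-butyl hydroperoxide CC(C)(C)OO
Why: Sharpless asymmetric epoxidation: the Ti–tartrate catalyst epoxidises only the allylic alcohol double bond, and L-(+)-DET should deliver oxygen to the face that gives the (2S,3R)-epoxy alcohol (C4 R, C5 S), the cis relation of C3 and C6 on the oxirane coming from the Z geometry of nerol.

Step 2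
Reactants: 2 (2S,3R)-2,3-epoxynerol
Product: 3 C6 tert-butyldimethylsilyl ether of 2
Conditions: TBSCl, imidazole, CH2Cl2, 0 °C → rt
Reagents that add atoms: tert-butyldimethylsilyl chloride CC(C)(C)[Si](C)(C)Cl
Why: Imidazole-promoted silylation of the primary alcohol masks C6–OH so that the later acetylation at C1 is unambiguous; no stereocentre is touched.

Step 3
Reactants: 3 C6 silyl ether
Product: 5 C1 aldehyde (4R,5S), via ozonide 4 (not isolated)
Conditions: O3, CH2Cl2, −78 °C; then Me2S, −78 °C → rt
Reagents that add atoms: ozone [O-][O+]=O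
Why: Ozonolysis with reductive work-up cleaves the only C=C bond, the electron-rich trisubstituted alkene, to the C1 aldehyde, the oxirane and the silyl ether being inert to ozone; no stereocentre is formed.

Step 4
Reactants: 5 C1 aldehyde
Product: 7 anti homoallylic alcohol (1S,4R,5S,10R), via borinate ester 6 (not isolated)
Conditions: trans-2-butene, n-BuLi, KOt-Bu, THF, −78 → −45 °C; (+)-Ipc2BOMe (from (−)-α-pinene), −78 °C; BF3·OEt2, then 5, −78 °C; then NaOH, H2O2, 0 °C → rt
Reagents that add atoms: trans-2-butene C/C=C/C (crotyl group, delivered as (E)-crotyl-B(Ipc)2 made in the flask); (+)-B-methoxydiisopinocampheylborane COB([C@H]1C[C@H]2C[C@@H]([C@@H]1C)C2(C)C)[C@H]1C[C@H]2C[C@@H]([C@@H]1C)C2(C)C (boron and Ipc groups, in 6 only)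
Why: Brown crotylboration: the (E)-crotylborane reacts through a chair Zimmerman–Traxler transition state, which gives the anti relation of C1–OH and C10–CH3, and the Ipc groups derived from (−)-α-pinene should direct attack to the Re face of the aldehyde, which gives 1S,10R under reagent control because the oxirane stereocentres are remote.

Step 5
Reactants: 7 anti homoallylic alcohol
Product: 8 C1 acetate
Conditions: Ac2O, pyridine, DMAP (cat.), CH2Cl2, 0 °C → rt
Reagents that add atoms: acetic anhydride CC(=O)OC(C)=O
Why: DMAP-catalysed acetylation installs the C1 acetate of the target on the only free hydroxyl group with retention of configuration.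

Step 6
Reactants: 8 C1 acetate
Product: 9 C6 primary alcohol
Conditions: TBAF, AcOH, THF, 0 °C → rt
Reagents that add atoms: none
Why: Fluoride-mediated desilylation, buffered with acetic acid so that the C1 acetate is not cleaved and the epoxy alcohol does not undergo Payne rearrangement.

Step 7
Reactants: 9 C6 primary alcohol
Product: 10 cis-epoxy aldehyde (C6 aldehyde)
Conditions: Dess–Martin periodinane, NaHCO3, CH2Cl2, 0 °C → rt
Reagents that add atoms: none
Why: Dess–Martin oxidation under bicarbonate buffer gives the cis-α,β-epoxy aldehyde without opening the oxirane, and the oxirane CH (C5) is not epimerised (its descriptor becomes R only because CHO outranks C4).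

Step 8
Reactants: 11 ethyl bromopyruvate
Product: 12 ethyl 3-acetoxy-2-oxopropanoate
Conditions: KOAc, 18-crown-6 (cat.), MeCN, 0 °C → rt
Reagents that add atoms: potassium acetate CC(=O)[O-].[K+]
Why: SN2 displacement of the activated α-bromo ketone by acetate introduces the C13 acetoxy group at the outset.

Step 9
Reactants: 12 ethyl 3-acetoxy-2-oxopropanoate
Product: 13 ethyl 2-(acetoxymethyl)-3,3-dibromoprop-2-enoate
Conditions: CBr4, PPh3, CH2Cl2, 0 °C
Reagents that add atoms: carbon tetrabromide BrC(Br)(Br)Br
Why: Ramirez dibromo-olefination (first stage of the Corey–Fuchs sequence) of the ketone carbonyl, which is far more electrophilic than the two ester carbonyls, turns C7 into a geminal dibromide.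

Step 10
Reactants: 10 cis-epoxy aldehyde; 13 ethyl 2-(acetoxymethyl)-3,3-dibromoprop-2-enoate
Product: 16 C7-bromobutenolide with C8=C9 vinyl group (1S,4R,5S,6R,10R), via magnesium carbenoid 14 (not isolated), via magnesium alkoxide 15 (not isolated)
Conditions: 13, i-PrMgCl, THF, −78 °C; then 10, −78 → 0 °C; aq NH4Cl
Reagents that add atoms: none
Why: Bromine–magnesium exchange of the gem-dibromoacrylate at the bromine cis to the ester gives a chelate-stabilised alkylidene magnesium carbenoid that adds to the aldehyde faster than to the acetates at −78 °C; Felkin–Anh (Cornforth) attack anti to the oxirane C5–O bond should set C6 anti to the epoxide oxygen as in the target (formally 6R here because Br raises the rank of C7), and the alkoxide, held cis to the ester, lactonises to the butenolide while the second bromine stays on C7.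

Step 11
Reactants: 16 C7-bromobutenolide with vinyl group
Product: 18 C8 primary alcohol, via B-alkyl-9-BBN 17 (not isolated)
Conditions: 9-BBN, THF, 0 °C → rt; then pH 7 phosphate buffer, 30% H2O2, 0 °C → rt
Reagents that add atoms: 9-borabicyclo[3.3.1]nonane C1CCC2CCCC1B2 (boron, in 17 only); hydrogen peroxide OO (oxygen of the C8 hydroxyl)
Why: Hydroboration–oxidation: 9-BBN adds only to the monosubstituted C8=C9 alkene with anti-Markovnikov regiochemistry, leaving the tetrasubstituted electron-poor bromobutenolide, the esters and the oxirane untouched, and oxidation at pH 7 avoids attack of hydroperoxide on the β-bromoenoate; no stereocentre is formed.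

Step 12
Reactants: 18 C8 primary alcohol
Product: 19 seco-aldehyde (C8 aldehyde and C7–Br)
Conditions: Dess–Martin periodinane, NaHCO3, CH2Cl2, 0 °C → rt
Reagents that add atoms: none
Why: Buffered Dess–Martin oxidation of the primary alcohol gives the C8 aldehyde; the α-carbon C9 is a CH2 group, so nothing can epimerise.

Step 13
Reactants: 19 seco-aldehyde
Product: 21 macrocyclic C8 alcohol (1S,4R,5S,6S,8S,10R), via alkenylchromium species 20 (not isolated)
Conditions: CrCl2 (excess), NiCl2 (cat.), DMSO/THF, rt, slow addition of 19 at high dilution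
Reagents that add atoms: none
Why: Nozaki–Hiyama–Kishi reaction: Ni(0), formed from NiCl2 and Cr(II), inserts into the C7–Br bond of the β-bromobutenolide, transmetalation gives the alkenylchromium(III) species 20, and this adds to the C8 aldehyde to give the chromium alkoxide of 21. The closest known reaction type is the Ni/Cr-mediated macrocyclisation of ω-formyl alkenyl halides to medium and large carbocycles, together with Ni/Cr couplings of β-haloacrylates with aldehydes. One ring is closed, the ten-membered carbocycle, through the C7–C8 bond in a 10-exo-trig addition of the vinyl metal to the carbonyl group, while the oxirane and the butenolide are already in place. The new stereocentre C8 is under substrate control: allylic 1,3-strain with the C13 acetoxymethyl group should turn the aldehyde hydrogen toward C11, and the tether, which leaves C6 on one face of the planar butenolide, should bring C9 to C8 from the opposite face, so that C7 attacks the Re face of the aldehyde and 8S results. The step needs chemoselectivity for the vinylic C–Br bond and the aldehyde, which the mild Ni/Cr pair secures in the presence of two acetates, the lactone and the oxirane, and it needs cyclisation to outrun oligomerisation, which slow addition at high dilution and the two rigid elements of the chain (cis-oxirane and butenolide) secure.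

Step 14
Reactants: 21 macrocyclic C8 alcohol
Product: 22 target (CNP0287840.1)
Conditions: tiglic acid, 2,4,6-trichlorobenzoyl chloride, Et3N, toluene, rt; then 21, DMAP, rt
Reagents that add atoms: tiglic acid C/C=C(\C)C(=O)O
Why: Yamaguchi esterification: the mixed anhydride of tiglic acid acylates the hindered allylic C8–OH under DMAP catalysis with retention at C8 and without E/Z isomerisation of the tiglate, and the weakly basic medium should not deprotonate C6–H next to the oxirane.

**Compound list**

1 | nerol, (2Z)-3,7-dimethylocta-2,6-dien-1-ol | CC(C)=CCC/C(C)=C\CO | starting material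
2 | [(2S,3R)-3-methyl-3-(4-methylpent-3-en-1-yl)oxiran-2-yl]methanol (4R,5S) | CC(C)=CCC[C@@]1(C)O[C@H]1CO | intermediate
3 | tert-butyldimethylsilyl ether of 2 (4R,5S) | CC(C)=CCC[C@@]1(C)O[C@H]1CO[Si](C)(C)C(C)(C)C | intermediate
4 | secondary ozonide of 3 (3,3-dimethyl-1,2,4-trioxolane carrying the epoxy chain; both epimers at the trioxolane CH) | CC1(C)OOC(CC[C@@]2(C)O[C@H]2CO[Si](C)(C)C(C)(C)C)O1 | intermediate
5 | 3-[(2R,3S)-3-{[tert-butyl(dimethyl)silyl]oxymethyl}-2-methyloxiran-2-yl]propanal (C1 aldehyde) | O=CCC[C@@]1(C)O[C@H]1CO[Si](C)(C)C(C)(C)C | intermediate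
6 | bis(isopinocampheyl)borinate ester of 7 | C=C[C@@H](C)[C@@H](OB([C@H]1C[C@H]2C[C@@H]([C@@H]1C)C2(C)C)[C@H]1C[C@H]2C[C@@H]([C@@H]1C)C2(C)C)CC[C@@]1(C)O[C@H]1CO[Si](C)(C)C(C)(C)C | intermediate
7 | (3S,4R)-1-[(2R,3S)-3-{[tert-butyl(dimethyl)silyl]oxymethyl}-2-methyloxiran-2-yl]-4-methylhex-5-en-3-ol (1S,4R,5S,10R; anti) | C=C[C@@H](C)[C@@H](O)CC[C@@]1(C)O[C@H]1CO[Si](C)(C)C(C)(C)C | intermediate
8 | C1 acetate of 7 | C=C[C@@H](C)[C@@H](OC(C)=O)CC[C@@]1(C)O[C@H]1CO[Si](C)(C)C(C)(C)C | intermediate
9 | C6 primary alcohol: C1 acetate, 4R,5S-oxirane, C8=C9 vinyl (1S,4R,5S,10R) | C=C[C@@H](C)[C@@H](OC(C)=O)CC[C@@]1(C)O[C@H]1CO | intermediate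
10 | (2R,3R)-3-[(3S,4R)-3-acetoxy-4-methylhex-5-en-1-yl]-3-methyloxirane-2-carbaldehyde (cis-epoxy aldehyde) | C=C[C@@H](C)[C@@H](OC(C)=O)CC[C@@]1(C)O[C@H]1C=O | intermediate
11 | ethyl bromopyruvate | CCOC(=O)C(=O)CBr | starting material
12 | ethyl 3-acetoxy-2-oxopropanoate | CCOC(=O)C(=O)COC(C)=O | intermediate
13 | ethyl 2-(acetoxymethyl)-3,3-dibromoprop-2-enoate | CCOC(=O)C(COC(C)=O)=C(Br)Br | intermediate
14 | ethyl (2E)-2-(acetoxymethyl)-3-bromo-3-(chloromagnesio)prop-2-enoate (Mg cis to the ester) | Cl[Mg]/C(Br)=C(\C(=O)OCC)COC(C)=O | intermediate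
15 | chloromagnesium alkoxide of the (2E)-γ-hydroxy ester from 10 and 14 (C6–O–MgCl, C7–Br, CO2Et cis to C6) | C=C[C@@H](C)[C@@H](OC(C)=O)CC[C@@]1(C)O[C@H]1[C@@H](O[Mg]Cl)/C(Br)=C(/COC(C)=O)C(=O)OCC | intermediate
16 | (5R)-3-(acetoxymethyl)-4-bromo-5-{(2S,3R)-3-[(3S,4R)-3-acetoxy-4-methylhex-5-en-1-yl]-3-methyloxiran-2-yl}furan-2(5H)-one (1S,4R,5S,6R,10R) | C=C[C@@H](C)[C@@H](OC(C)=O)CC[C@@]1(C)O[C@H]1[C@H]1OC(=O)C(COC(C)=O)=C1Br | intermediate
17 | B-alkyl-9-borabicyclo[3.3.1]nonane from 16 (boron on C8) | C1CCC2CCCC1B2CC[C@@H](C)[C@@H](OC(C)=O)CC[C@@]1(C)O[C@H]1[C@H]1OC(=O)C(COC(C)=O)=C1Br | intermediate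
18 | C8 primary alcohol of the bromobutenolide (1S,4R,5S,6R,10R) | OCC[C@@H](C)[C@@H](OC(C)=O)CC[C@@]1(C)O[C@H]1[C@H]1OC(=O)C(COC(C)=O)=C1Br | intermediate
19 | seco-aldehyde: C8 aldehyde, C7–Br butenolide (1S,4R,5S,6R,10R) | O=CC[C@@H](C)[C@@H](OC(C)=O)CC[C@@]1(C)O[C@H]1[C@H]1OC(=O)C(COC(C)=O)=C1Br | intermediate
20 | alkenylchromium(III) dichloride from 19 (Cr on C7) | O=CC[C@@H](C)[C@@H](OC(C)=O)CC[C@@]1(C)O[C@H]1[C@H]1OC(=O)C(COC(C)=O)=C1[Cr](Cl)Cl | intermediate
21 | macrocyclic C8 alcohol: 1,13-diacetoxy-4,5-epoxy-8-hydroxygermacr-7(11)-en-12,6-olide (1S,4R,5S,6S,8S,10R) | O[C@H]1C[C@@H](C)[C@@H](OC(C)=O)CC[C@@]2(C)O[C@H]2[C@H]2OC(=O)C(COC(C)=O)=C12 | intermediate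
22 | CNP0287840.1, the 8-O-tiglate of 21 (1S,4R,5S,6S,8S,10R) | C/C=C(\C)C(=O)O[C@H]1C[C@@H](C)[C@@H](OC(C)=O)CC[C@@]2(C)O[C@H]2[C@H]2OC(=O)C(COC(C)=O)=C12 | target

**Step count and risks**

Total step count: 14. Longest linear sequence: 12 steps (nerol to 22: steps 1–7 and 10–14); the acrylate branch has 2 steps (8, 9).

Steps most likely to fail:

Step 13. The ring closure may proceed with poor or opposite facial selectivity at the C8 aldehyde, because the stereochemical argument rests on an untested macrocyclic transition state. The vinylchromium species may also lose the lactone oxygen by β-elimination before it cyclises; the fallback below addresses only the stereochemistry. Fallback, from 19 back to 21: the Ni/Cr closure is run without relying on its facial bias and taken on as the mixture of 21 and the C8 epimer of 21 F1. Dess–Martin oxidation converts both into one compound, the macrocyclic C8 ketone F2. Corey–Bakshi–Shibata reduction with the oxazaborolidine antipode that gives 8S (catecholborane, −78 °C) then sets C8 under reagent control and returns 21.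

Step 10. Magnesium chelation between the aldehyde oxygen and the oxirane oxygen may erode Felkin control, which would give poor facial selectivity at C6. Fallback, from 10 back to 16: the carbonyl addition is replaced by an acylation followed by a reagent-controlled reduction. Pinnick oxidation of 10 (NaClO2, NaH2PO4, 2-methyl-2-butene) gives the epoxy acid F3. 2,2′-Dipyridyl disulfide and PPh3 convert it into the S-(2-pyridyl) thioester F4. Carbenoid 14 is acylated by F4 at −78 °C (Mukaiyama ketone synthesis) to give the keto ester F5. CBS reduction of the C6 ketone gives the hydroxy ester F6, which lactonises to 16.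

Step 11. Peroxide or borane may attack the β-bromobutenolide during hydroboration–oxidation, by addition–elimination at C7 or reduction of the lactone. Fallback, from 16 directly to 19: the terminal alkene is oxidised to the aldehyde in one operation by an aldehyde-selective, nitrite-modified Wacker oxidation (PdCl2(PhCN)2, CuCl2, AgNO2, O2, t-BuOH/MeNO2). This avoids both borane and peroxide and skips 18; it makes no new compound F0.

**Further compounds**

F1 | step 13 | C8 epimer of 21 (1S,4R,5S,6S,8R,10R) | O[C@@H]1C[C@@H](C)[C@@H](OC(C)=O)CC[C@@]2(C)O[C@H]2[C@H]2OC(=O)C(COC(C)=O)=C12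
F2 | step 13 | macrocyclic C8 ketone (1,13-diacetoxy-4,5-epoxy-8-oxogermacr-7(11)-en-12,6-olide) | O=C1C[C@@H](C)[C@@H](OC(C)=O)CC[C@@]2(C)O[C@H]2[C@H]2OC(=O)C(COC(C)=O)=C12
F3 | step 10 | (2R,3R)-3-[(3S,4R)-3-acetoxy-4-methylhex-5-en-1-yl]-3-methyloxirane-2-carboxylic acid | C=C[C@@H](C)[C@@H](OC(C)=O)CC[C@@]1(C)O[C@H]1C(=O)O
F4 | step 10 | S-(pyridin-2-yl) thioester of F3 | C=C[C@@H](C)[C@@H](OC(C)=O)CC[C@@]1(C)O[C@H]1C(=O)Sc1ccccn1
F5 | step 10 | ethyl (2E)-2-(acetoxymethyl)-3-bromo-4-oxo-4-(epoxyalkyl)but-2-enoate (C6 ketone) | C=C[C@@H](C)[C@@H](OC(C)=O)CC[C@@]1(C)O[C@H]1C(=O)/C(Br)=C(/COC(C)=O)C(=O)OCC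
F6 | step 10 | ethyl (2E)-2-(acetoxymethyl)-3-bromo-4-hydroxy-4-(epoxyalkyl)but-2-enoate (free C6 alcohol, configured as in 16) | C=C[C@@H](C)[C@@H](OC(C)=O)CC[C@@]1(C)O[C@H]1[C@@H](O)/C(Br)=C(/COC(C)=O)C(=O)OCC
F0 | step 11 | none | none
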